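My unit for this repeat was the cover, C: moles of partner charged per mole of both substrates together, 2.00 for the new flask and 0.972 for beta.

- beta: left-handed substrate 0.72 M; right-handed substrate 0.72 M; partner 1.4 M (fed, over 4.0 h); run made earlier; the fed solution adds 0.20 times the starting volume
- flask: left-handed substrate 0.72 M; partner 2.88 M (fed, over 4.0 h); right-handed substrate 0.72 M; time 2.5 d; the fed solution adds 0.20 times the starting volume

- beta (time / d: left-handed product / %, right-handed product / %): 0.125: 31.8, 18.3; 0.417: 55.4, 34.7; 0.625: 57.3, 36.1; 1.04: 57.8, 36.6; 1.67: 59.1, 38.1; 2.08: 58.8, 38.1; 2.50: 59.6, 37.7

(scatter of a reading: 0.5 percentage points)

- partner is single-handed; left-handed substrate and right-handed substrate are mirror images of each other, charged as a racemate, each of them at the stated concentration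
- charges are per starting volume, the dose included; the dosed solution carries all of it
- the reaction counts as stopped when no species that holds the left-handed substrate and right-handed substrate together changes by six tenths of a point or more over the second half of the time
- the handed part of partner does not stay in what it makes, so the products of the two hands are mirror images too

- at 2.5 d, what has stopped the reaction, if anything has (the partner has run out first / all of the left-handed substrate has reacted / it is still moving / forward and back rates have come level)
- the left-handed product standing at 2.5 d, as a percentage of the left-handed substrate and right-handed substrate together charged
- the right-handed product standing at 2.5 d, as a percentage of the left-handed substrate and right-handed substrate together charged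

In beta the two products together read 97.3 % at 2.50 d, close to that cover. I therefore took one mole of partner to make one mole of product of either hand, with partner as the limiting reagent in beta. My rule, for this recipe given time to finish, was that the products together reach the smaller of C and 100%. Above one, the share of partner left over is one minus one over C.

The new flask stood above one, so I reckoned on the products together reaching 100% and on 50.0 % of its partner remaining. I kept the charge at 2.88 M and the time at 2.5 d. The two things to watch in the flask were the sum of the products and the partner left.

The cover gave no split. Left-handed substrate was 50.0 % of the charge, yet beta's left-handed product read 59.6 %, which is 9.6 percentage points above it. Right-handed substrate had therefore crossed over, and I expected the flask's left-handed product to lie above 50.0 %, by an amount C could not give.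

The forecast said that what had stopped the reaction at 2.5 d was this: all of the left-handed substrate has reacted; it put the left-handed product at 52.5 % and the right-handed product at 47.5 %, on the ground that “Substrate is therefore consumed within about 0.3 d, leaving little time for interconversion.”

The flask gave 56.1 % left-handed and 43.9 % right-handed product at 2.50 d, and what had stopped it was this: all of the left-handed substrate has reacted.

    partner + left-handed substrate → left-handed product (k = 4.90 × 10⁻⁴ L mol⁻¹ s⁻¹)
    partner + right-handed substrate → right-handed product (k = 2.50 × 10⁻⁴ L mol⁻¹ s⁻¹)
    left-handed substrate ⇌ right-handed substrate (k = 6.80 × 10⁻⁵ s⁻¹)

A net 6.07 % of the charge had crossed from right-handed to left-handed substrate by then. The products together stood at 100 %, with 0 % left-handed and 0 % right-handed substrate remaining, and the partner left was 50 % against my 50.0 %. The neighbour flask, charged with 0.72 M of partner, has a cover of 0.500. Its partner stood at 0 % of its charge at 2.50 d, and its products were 31.9 % left-handed and 18.1 % right-handed, together 50.0 %.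

(The numbers in the tables are calculated for an exercise; noise was put on by code.)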